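**Remarks on the chemistry (assumptions)**

- The stereodescriptors of the SMILES are taken literally. Aryl and CH2OH are cis on the dihydrobenzofuran (2R,3R). Aryl, CH2OH and arylmethyl are all cis on the oxolane (3S,4R,5R), with the hydroxyl trans to CH2OH. Both benzylic ethers are therefore treated as the less stable epimers and are kept away from acid while their aryl groups are electron-rich.
- The sense of induction of the chiral bisoxazoline in step 16 cannot be predicted with confidence. The ligand enantiomer that favours the required C2 epimer is to be chosen by trial.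
- The anti-aldol of step 3 is assumed to follow the chelated-enolate facial sense of auxiliary alkylations, hence the (R)-auxiliary; the (S)-auxiliary is to be used if the sense is the reverse.

Abbreviations: Ts = 4-methylbenzenesulfonyl, TBS = tert-butyldimethylsilyl, Bn = benzyl. Benzofuran locants: O1, C2 (aryl), C3 (CH2OH), C3a, C7a. Oxolane locants: O1, C2 (CH2), C3 (OH and arylmethyl), C4 (CH2OH), C5 (aryl).

**Retrosynthetic overview**

1. Target ⇐ O-debenzylation and desilylation ⇐ cis-3-hydroxymethyl dihydrobenzofuran ⇐ hydroboration of a 3-methylidene-2-aryl-2,3-dihydrobenzofuran on the face opposite the C2 aryl group.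
2. Key disconnection: O1–C2 and C3a–C3 of the dihydrobenzofuran, formed together by a palladium-catalysed enantioselective heteroannulation of 1-arylallene 23 with o-iodophenol 20. The enabling feature is in the guaiacyl ring on oxolane C5: the phenolic oxygen (future O1) sits next to the only unsubstituted ortho carbon (future C3a), so iodine can be placed there and the O/C pair adds across the C2–C3 unit; the cis CH2OH/H pair at C3 maps back onto an exocyclic methylidene.
3. Oxolane ⇐ cis-disubstituted γ-lactone from an anti-aldol of a succinyl oxazolidinone with vanillin tosylate; enolate benzylation and enolate hydroxylation from the open face, then lactol reduction. The tosyloxy group keeps the benzylic carbon from ionising.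
4. Ring order: γ-lactone (step 3) → oxolane (step 11) → furan ring of the dihydrobenzofuran (step 16).

Key step: step 16

**Route**

Step 1
Reactants: 1 vanillin
Product: 2 vanillin tosylate (4-formyl-2-methoxyphenyl 4-methylbenzenesulfonate)
Conditions: TsCl, Et3N, DMAP (cat.), CH2Cl2, 0 °C → rt
Reagents that add atoms: 4-methylbenzenesulfonyl chloride, Cc1ccc(cc1)S(Cl)(=O)=O
Why: O-sulfonylation of a phenol; the tosylate is chosen as an electron-withdrawing mask that later suppresses benzylic ionisation and activates the aldehyde for the aldol.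

Step 2
Reactants: 3 (R)-4-benzyl-1,3-oxazolidin-2-one; 4 methyl 4-chloro-4-oxobutanoate
Product: 5 methyl 4-[(4R)-4-benzyl-2-oxo-1,3-oxazolidin-3-yl]-4-oxobutanoate
Conditions: n-BuLi, THF, −78 °C; then 4, −78 → 0 °C
Reagents that add atoms: none
Why: N-acylation of the lithiated oxazolidinone by an acid chloride, the standard entry to chiral N-acyloxazolidinones.

Step 3
Reactants: 5 methyl 4-[(4R)-4-benzyl-2-oxo-1,3-oxazolidin-3-yl]-4-oxobutanoate; 2 vanillin tosylate
Product: 8 cis-lactone imide (4R)-4-benzyl-3-{(2R,3S)-2-[3-methoxy-4-(tosyloxy)phenyl]-5-oxooxolane-3-carbonyl}-1,3-oxazolidin-2-one, via silyl-protected anti-aldol adduct 6 (not isolated), via anti-aldol hydroxy ester 7 (not isolated)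
Conditions: MgCl2 (20 mol %), Et3N, Me3SiCl, EtOAc, rt; then CF3CO2H, MeOH, rt; then TsOH·H2O (cat.), toluene, 60 °C
Reagents that add atoms: none
Why: Magnesium-halide-catalysed direct anti-aldol of an N-acyloxazolidinone (Evans-type auxiliary aldol under soft enolisation): the chelated magnesium Z-enolate should be attacked by the aromatic aldehyde on the face opposite the auxiliary benzyl group to give the anti (3S,4R) adduct, which silylation removes from equilibrium, and acid-catalysed lactonisation then closes the γ-lactone with retention at the carbinol carbon (the tosyloxy-deactivated ring does not ionise), so aryl and acyl end up cis.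

Step 4
Reactants: 8 cis-lactone imide
Product: 10 (2R,3S)-2-[3-methoxy-4-(tosyloxy)phenyl]-5-oxooxolane-3-carboxylic acid, via lactone peroxy acid 9 (not isolated)
Conditions: LiOH, H2O2, THF–H2O, 0 °C; then Na2SO3 (aq.); then HCl to pH 2
Reagents that add atoms: hydrogen peroxide, OO
Why: Hydroperoxide cleavage of the exocyclic imide carbonyl (standard auxiliary removal) followed by sulfite reduction of the peracid; any ring-opened hydroxy acid should re-lactonise on acidification.

Step 5
Reactants: 10 (2R,3S)-2-[3-methoxy-4-(tosyloxy)phenyl]-5-oxooxolane-3-carboxylic acid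
Product: 11 4-[(2R,3R)-3-(hydroxymethyl)-5-oxooxolan-2-yl]-2-methoxyphenyl 4-methylbenzenesulfonate
Conditions: BH3·SMe2, THF, 0 °C → rt; then H2O
Reagents that add atoms: none
Why: Chemoselective borane reduction of a carboxylic acid in the presence of a γ-lactone and an aryl sulfonate (the usual paraconic acid reduction), under non-basic conditions that avoid lactone migration to the new hydroxyl.

Step 6
Reactants: 11 hydroxymethyl lactone
Product: 12 4-[(2R,3R)-3-{[(tert-butyldimethylsilyl)oxy]methyl}-5-oxooxolan-2-yl]-2-methoxyphenyl 4-methylbenzenesulfonate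
Conditions: TBSCl, imidazole, DMF, 0 °C → rt
Reagents that add atoms: tert-butyldimethylsilyl chloride, CC(C)(C)[Si](C)(C)Cl
Why: Silylation of the primary alcohol blocks translactonisation and protects it through the enolate steps.

Step 7
Reactants: 13 [4-(benzyloxy)-3-methoxyphenyl]methanol
Product: 14 1-(benzyloxy)-4-(bromomethyl)-2-methoxybenzene
Conditions: PBr3, Et2O, 0 °C
Reagents that add atoms: phosphorus tribromide, BrP(Br)Br
Why: Conversion of a benzylic alcohol into the bromide with PBr3; the product is used at once.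

Step 8
Reactants: 12 silyl ether lactone; 14 1-(benzyloxy)-4-(bromomethyl)-2-methoxybenzene
Product: 15 4-[(2R,3R,4S)-4-{[4-(benzyloxy)-3-methoxyphenyl]methyl}-3-{[(tert-butyldimethylsilyl)oxy]methyl}-5-oxooxolan-2-yl]-2-methoxyphenyl 4-methylbenzenesulfonate
Conditions: LiN(SiMe3)2, THF, −78 °C; then 14, DMPU, −78 → −40 °C
Reagents that add atoms: none
Why: Alkylation of a γ-butyrolactone lithium enolate; the cis aryl and CH2OTBS groups block one face, so the benzyl bromide should enter anti to both.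

Step 9
Reactants: 15 α-benzyl lactone
Product: 16 4-[(2R,3R,4S)-4-{[4-(benzyloxy)-3-methoxyphenyl]methyl}-4-hydroxy-3-{[(tert-butyldimethylsilyl)oxy]methyl}-5-oxooxolan-2-yl]-2-methoxyphenyl 4-methylbenzenesulfonate
Conditions: KN(SiMe3)2, THF, −78 °C; then 2-(phenylsulfonyl)-3-phenyloxaziridine, −78 °C; then AcOH
Reagents that add atoms: 2-(phenylsulfonyl)-3-phenyloxaziridine, O=S(=O)(c1ccccc1)N1OC1c1ccccc1
Why: Enolate oxidation with an N-sulfonyloxaziridine (Davis hydroxylation): oxygen is delivered to the same open face, which turns the arylmethyl group onto the face of the CH2OTBS and aryl groups and sets the tertiary carbinol with hydroxyl trans to CH2OTBS.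

Step 10
Reactants: 16 α-hydroxy lactone
Product: 17 lactol 4-[(2R,3R,4S)-4-{[4-(benzyloxy)-3-methoxyphenyl]methyl}-4,5-dihydroxy-3-{[(tert-butyldimethylsilyl)oxy]methyl}oxolan-2-yl]-2-methoxyphenyl 4-methylbenzenesulfonate (both C5 epimers)
Conditions: i-Bu2AlH (3 equiv), CH2Cl2, −78 °C; then KNaC4H4O6 (aq.)
Reagents that add atoms: none
Why: Partial reduction of a lactone to the lactol at low temperature; the aryl sulfonate and the silyl ether are inert to the hydride at −78 °C.

Step 11
Reactants: 17 lactol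
Product: 18 4-[(2R,3R,4S)-4-{[4-(benzyloxy)-3-methoxyphenyl]methyl}-4-hydroxy-3-{[(tert-butyldimethylsilyl)oxy]methyl}oxolan-2-yl]-2-methoxyphenyl 4-methylbenzenesulfonate
Conditions: Et3SiH, BF3·OEt2, CH2Cl2, −78 → −30 °C
Reagents that add atoms: none
Why: Ionic reduction of a lactol (oxocarbenium ion trapped by silane), the standard lactone-to-cyclic-ether sequence of lignan synthesis; the tosyloxy group makes the aryl ring electron-poor, so the benzylic C–O bond should not ionise and the cis arrangement at the aryl-bearing carbon is kept.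

Step 12
Reactants: 18 oxolane aryl tosylate
Product: 19 (3S,4R,5R)-3-{[4-(benzyloxy)-3-methoxyphenyl]methyl}-4-{[(tert-butyldimethylsilyl)oxy]methyl}-5-(4-hydroxy-3-methoxyphenyl)oxolan-3-ol
Conditions: Mg, MeOH, rt (ultrasound)
Reagents that add atoms: none
Why: Reductive S–O cleavage of an aryl sulfonate by magnesium in methanol (electron transfer) frees the phenol without acid and leaves benzyl and silyl ethers untouched.

Step 13
Reactants: 19 oxolane phenol
Product: 20 (3S,4R,5R)-3-{[4-(benzyloxy)-3-methoxyphenyl]methyl}-4-{[(tert-butyldimethylsilyl)oxy]methyl}-5-(4-hydroxy-3-iodo-5-methoxyphenyl)oxolan-3-ol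
Conditions: N-iodosuccinimide (1.0 equiv), DMF, 0 °C → rt
Reagents that add atoms: N-iodosuccinimide, O=C1CCC(=O)N1I
Why: Electrophilic aromatic iodination of the free phenol at its only open ortho position (para blocked, the other ortho position carries OMe); the benzyl-protected ring is much less activated in the absence of acid.

Step 14
Reactants: 21 4-(benzyloxy)-3-methoxybenzaldehyde
Product: 22 1-(benzyloxy)-4-ethynyl-2-methoxybenzene
Conditions: dimethyl (1-diazo-2-oxopropyl)phosphonate, K2CO3, MeOH, rt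
Reagents that add atoms: dimethyl (1-diazo-2-oxopropyl)phosphonate, COP(=O)(OC)C(=[N+]=[N-])C(C)=O
Why: Ohira–Bestmann (Seyferth–Gilbert) homologation of an aromatic aldehyde to the terminal alkyne.

Step 15
Reactants: 22 1-(benzyloxy)-4-ethynyl-2-methoxybenzene
Product: 23 1-(benzyloxy)-2-methoxy-4-(propa-1,2-dien-1-yl)benzene
Conditions: (CH2O)n, CuI (0.5 equiv), i-Pr2NH, 1,4-dioxane, reflux
Reagents that add atoms: formaldehyde (as paraformaldehyde), C=O
Why: Crabbé homologation of a terminal alkyne to the monosubstituted allene (Mannich reaction, then hydride shift with loss of imine); the electron-rich allene is used promptly.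

Step 16
Reactants: 20 iodophenol oxolane; 23 1-(benzyloxy)-2-methoxy-4-(propa-1,2-dien-1-yl)benzene (3 equiv)
Product: 24 (3S,4R,5R)-5-{(2S)-2-[4-(benzyloxy)-3-methoxyphenyl]-7-methoxy-3-methylidene-2,3-dihydro-1-benzofuran-5-yl}-3-{[4-(benzyloxy)-3-methoxyphenyl]methyl}-4-{[(tert-butyldimethylsilyl)oxy]methyl}oxolan-3-ol
Conditions: Pd(OAc)2 (5 mol %), 2,2'-(propane-2,2-diyl)bis(4-phenyl-4,5-dihydro-1,3-oxazole) (10 mol %, whichever enantiomer leads to the 2S epimer 24), Ag3PO4, DMF, 60–80 °C
Reagents that add atoms: none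
Why: Oxidative addition of the C–I bond of 20 to zerovalent palladium (formed in situ), carbopalladation of the terminal C=C of allene 23 with aryl transfer to the central carbon (C3a–C3 bond) and capture of the resulting 1,2-diaryl π-allyl palladium cation by the silver-generated phenoxide at the aryl-bearing terminus (O1–C2 bond) should give 24 and return zerovalent palladium. The closest known reaction type is the Larock heteroannulation of 1,2-dienes by aryl iodides that carry an ortho OH or NH group, which has an enantioselective form with chiral bisoxazoline ligands and Ag3PO4. The furan ring closes by 5-exo attack of oxygen on the allyl terminus, which leaves the other terminus as the exocyclic methylidene. The new stereocentre C2 is under ligand control: the diastereomeric π-allyl complexes should interconvert by π–σ–π isomerisation through the CH2 terminus faster than C–O bond formation, so the ligand selects the face that is attacked and the remote oxolane stereocentres are not expected to interfere (the descriptor is 2S here only because C3 is sp2; the arrangement is that of 2R in the target). The step needs attack at the benzylic terminus and not at CH2, which follows the known preference of these annulations for the more substituted terminus and is reinforced by the 4-benzyloxy-3-methoxyphenyl group that stabilises positive charge there. It also needs the exocyclic alkene to stay out of conjugation with the ring, which the halide-free silver conditions and the moderate temperature are meant to secure.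

Step 17
Reactants: 24 3-methylidene dihydrobenzofuran
Product: 26 (3S,4R,5R)-5-{(2R,3R)-2-[4-(benzyloxy)-3-methoxyphenyl]-3-(hydroxymethyl)-7-methoxy-2,3-dihydro-1-benzofuran-5-yl}-3-{[4-(benzyloxy)-3-methoxyphenyl]methyl}-4-{[(tert-butyldimethylsilyl)oxy]methyl}oxolan-3-ol, via cis B-alkyl-9-BBN adduct 25 (not isolated)
Conditions: 9-BBN (4 equiv), THF, 0 °C → rt; then NaOH (aq.), H2O2, 0 °C → rt
Reagents that add atoms: hydrogen peroxide, OO
Why: Hydroboration–oxidation of a 1,1-disubstituted styrene-type alkene: boron adds to the terminal carbon and hydrogen to C3 from the face opposite the C2 aryl group (substrate control on a flat five-membered ring), so CH2OH should end up cis to the aryl group, (2R,3R); excess 9-BBN covers the free tertiary hydroxyl.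

Step 18
Reactants: 26 silyl-protected cis alcohol
Product: 27 (3S,4R,5R)-5-{(2R,3R)-2-[4-(benzyloxy)-3-methoxyphenyl]-3-(hydroxymethyl)-7-methoxy-2,3-dihydro-1-benzofuran-5-yl}-3-{[4-(benzyloxy)-3-methoxyphenyl]methyl}-4-(hydroxymethyl)oxolan-3-ol
Conditions: n-Bu4NF, AcOH, THF, 0 °C → rt
Reagents that add atoms: none
Why: Fluoride desilylation of a primary silyl ether, buffered and carried out while both phenols are still benzylated so that no phenoxide can open either cis benzylic ether.

Step 19
Reactants: 27 bis(benzyl ether) triol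
Product: 28 (3S,4R,5R)-5-[(2R,3R)-2-(4-hydroxy-3-methoxyphenyl)-3-(hydroxymethyl)-7-methoxy-2,3-dihydro-1-benzofuran-5-yl]-3-[(4-hydroxy-3-methoxyphenyl)methyl]-4-(hydroxymethyl)oxolan-3-ol (target)
Conditions: H2 (1 atm), Pd on carbon, EtOAc–MeOH, rt, stopped at full debenzylation
Reagents that add atoms: none
Why: Hydrogenolysis of aryl benzyl ethers over palladium is much faster than cleavage of the two cyclic benzylic C–O bonds, so both phenols should be freed under neutral conditions without touching the cis stereocentres.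

**Compound list**

1 | vanillin (4-hydroxy-3-methoxybenzaldehyde) | COc1cc(C=O)ccc1O | starting material
2 | 4-formyl-2-methoxyphenyl 4-methylbenzenesulfonate | COc1cc(C=O)ccc1OS(=O)(=O)c1ccc(C)cc1 | intermediate
3 | (R)-4-benzyl-1,3-oxazolidin-2-one | O=C1N[C@H](Cc2ccccc2)CO1 | starting material
4 | methyl 4-chloro-4-oxobutanoate | COC(=O)CCC(Cl)=O | starting material
5 | methyl 4-[(4R)-4-benzyl-2-oxo-1,3-oxazolidin-3-yl]-4-oxobutanoate | COC(=O)CCC(=O)N1[C@H](Cc2ccccc2)COC1=O | intermediate
6 | methyl (3S,4R)-3-{[(4R)-4-benzyl-2-oxo-1,3-oxazolidin-3-yl]carbonyl}-4-[3-methoxy-4-(tosyloxy)phenyl]-4-[(trimethylsilyl)oxy]butanoate | C[Si](C)(C)O[C@@H](c1ccc(OS(=O)(=O)c2ccc(C)cc2)c(OC)c1)[C@H](CC(=O)OC)C(=O)N1[C@H](Cc2ccccc2)COC1=O | intermediate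
7 | methyl (3S,4R)-3-{[(4R)-4-benzyl-2-oxo-1,3-oxazolidin-3-yl]carbonyl}-4-hydroxy-4-[3-methoxy-4-(tosyloxy)phenyl]butanoate | O[C@@H](c1ccc(OS(=O)(=O)c2ccc(C)cc2)c(OC)c1)[C@H](CC(=O)OC)C(=O)N1[C@H](Cc2ccccc2)COC1=O | intermediate
8 | (4R)-4-benzyl-3-{(2R,3S)-2-[3-methoxy-4-(tosyloxy)phenyl]-5-oxooxolane-3-carbonyl}-1,3-oxazolidin-2-one (aryl and acyl cis) | O=C1O[C@@H](c2ccc(OS(=O)(=O)c3ccc(C)cc3)c(OC)c2)[C@H](C1)C(=O)N1[C@H](Cc2ccccc2)COC1=O | intermediate
9 | (2R,3S)-2-[3-methoxy-4-(tosyloxy)phenyl]-5-oxooxolane-3-carboperoxoic acid | O=C1O[C@@H](c2ccc(OS(=O)(=O)c3ccc(C)cc3)c(OC)c2)[C@H](C1)C(=O)OO | intermediate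
10 | (2R,3S)-2-[3-methoxy-4-(tosyloxy)phenyl]-5-oxooxolane-3-carboxylic acid | O=C1O[C@@H](c2ccc(OS(=O)(=O)c3ccc(C)cc3)c(OC)c2)[C@H](C1)C(=O)O | intermediate
11 | 4-[(2R,3R)-3-(hydroxymethyl)-5-oxooxolan-2-yl]-2-methoxyphenyl 4-methylbenzenesulfonate | O=C1O[C@@H](c2ccc(OS(=O)(=O)c3ccc(C)cc3)c(OC)c2)[C@H](C1)CO | intermediate
12 | 4-[(2R,3R)-3-{[(tert-butyldimethylsilyl)oxy]methyl}-5-oxooxolan-2-yl]-2-methoxyphenyl 4-methylbenzenesulfonate | O=C1O[C@@H](c2ccc(OS(=O)(=O)c3ccc(C)cc3)c(OC)c2)[C@H](C1)CO[Si](C)(C)C(C)(C)C | intermediate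
13 | [4-(benzyloxy)-3-methoxyphenyl]methanol | COc1cc(CO)ccc1OCc1ccccc1 | starting material
14 | 1-(benzyloxy)-4-(bromomethyl)-2-methoxybenzene | COc1cc(CBr)ccc1OCc1ccccc1 | intermediate
15 | 4-[(2R,3R,4S)-4-{[4-(benzyloxy)-3-methoxyphenyl]methyl}-3-{[(tert-butyldimethylsilyl)oxy]methyl}-5-oxooxolan-2-yl]-2-methoxyphenyl 4-methylbenzenesulfonate | COc1cc(C[C@@H]2C(=O)O[C@@H](c3ccc(OS(=O)(=O)c4ccc(C)cc4)c(OC)c3)[C@H]2CO[Si](C)(C)C(C)(C)C)ccc1OCc1ccccc1 | intermediate
16 | 4-[(2R,3R,4S)-4-{[4-(benzyloxy)-3-methoxyphenyl]methyl}-4-hydroxy-3-{[(tert-butyldimethylsilyl)oxy]methyl}-5-oxooxolan-2-yl]-2-methoxyphenyl 4-methylbenzenesulfonate | COc1cc(C[C@@]2(O)C(=O)O[C@@H](c3ccc(OS(=O)(=O)c4ccc(C)cc4)c(OC)c3)[C@H]2CO[Si](C)(C)C(C)(C)C)ccc1OCc1ccccc1 | intermediate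
17 | 4-[(2R,3R,4S)-4-{[4-(benzyloxy)-3-methoxyphenyl]methyl}-4,5-dihydroxy-3-{[(tert-butyldimethylsilyl)oxy]methyl}oxolan-2-yl]-2-methoxyphenyl 4-methylbenzenesulfonate (lactol, both C5 epimers) | COc1cc(C[C@@]2(O)C(O)O[C@@H](c3ccc(OS(=O)(=O)c4ccc(C)cc4)c(OC)c3)[C@H]2CO[Si](C)(C)C(C)(C)C)ccc1OCc1ccccc1 | intermediate
18 | 4-[(2R,3R,4S)-4-{[4-(benzyloxy)-3-methoxyphenyl]methyl}-4-hydroxy-3-{[(tert-butyldimethylsilyl)oxy]methyl}oxolan-2-yl]-2-methoxyphenyl 4-methylbenzenesulfonate | COc1cc(C[C@@]2(O)CO[C@@H](c3ccc(OS(=O)(=O)c4ccc(C)cc4)c(OC)c3)[C@H]2CO[Si](C)(C)C(C)(C)C)ccc1OCc1ccccc1 | intermediate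
19 | (3S,4R,5R)-3-{[4-(benzyloxy)-3-methoxyphenyl]methyl}-4-{[(tert-butyldimethylsilyl)oxy]methyl}-5-(4-hydroxy-3-methoxyphenyl)oxolan-3-ol | COc1cc(C[C@@]2(O)CO[C@@H](c3ccc(O)c(OC)c3)[C@H]2CO[Si](C)(C)C(C)(C)C)ccc1OCc1ccccc1 | intermediate
20 | (3S,4R,5R)-3-{[4-(benzyloxy)-3-methoxyphenyl]methyl}-4-{[(tert-butyldimethylsilyl)oxy]methyl}-5-(4-hydroxy-3-iodo-5-methoxyphenyl)oxolan-3-ol | COc1cc(C[C@@]2(O)CO[C@@H](c3cc(I)c(O)c(OC)c3)[C@H]2CO[Si](C)(C)C(C)(C)C)ccc1OCc1ccccc1 | intermediate
21 | 4-(benzyloxy)-3-methoxybenzaldehyde | COc1cc(C=O)ccc1OCc1ccccc1 | starting material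
22 | 1-(benzyloxy)-4-ethynyl-2-methoxybenzene | COc1cc(C#C)ccc1OCc1ccccc1 | intermediate
23 | 1-(benzyloxy)-2-methoxy-4-(propa-1,2-dien-1-yl)benzene | COc1cc(C=C=C)ccc1OCc1ccccc1 | intermediate
24 | (3S,4R,5R)-5-{(2S)-2-[4-(benzyloxy)-3-methoxyphenyl]-7-methoxy-3-methylidene-2,3-dihydro-1-benzofuran-5-yl}-3-{[4-(benzyloxy)-3-methoxyphenyl]methyl}-4-{[(tert-butyldimethylsilyl)oxy]methyl}oxolan-3-ol | COc1cc(C[C@@]2(O)CO[C@@H](c3cc(OC)c4c(c3)C(=C)[C@H](c3ccc(OCc5ccccc5)c(OC)c3)O4)[C@H]2CO[Si](C)(C)C(C)(C)C)ccc1OCc1ccccc1 | intermediate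
25 | B-alkyl-9-borabicyclo[3.3.1]nonane adduct of 24, boron on the exocyclic CH2, CH2B cis to the C2 aryl group (drawn with the tertiary hydroxyl free; under excess 9-BBN it is expected to be carried as its borinate) | COc1cc(C[C@@]2(O)CO[C@@H](c3cc(OC)c4c(c3)[C@H](CB5C6CCCC5CCC6)[C@H](c3ccc(OCc5ccccc5)c(OC)c3)O4)[C@H]2CO[Si](C)(C)C(C)(C)C)ccc1OCc1ccccc1 | intermediate
26 | (3S,4R,5R)-5-{(2R,3R)-2-[4-(benzyloxy)-3-methoxyphenyl]-3-(hydroxymethyl)-7-methoxy-2,3-dihydro-1-benzofuran-5-yl}-3-{[4-(benzyloxy)-3-methoxyphenyl]methyl}-4-{[(tert-butyldimethylsilyl)oxy]methyl}oxolan-3-ol | COc1cc(C[C@@]2(O)CO[C@@H](c3cc(OC)c4c(c3)[C@H](CO)[C@H](c3ccc(OCc5ccccc5)c(OC)c3)O4)[C@H]2CO[Si](C)(C)C(C)(C)C)ccc1OCc1ccccc1 | intermediate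
27 | (3S,4R,5R)-5-{(2R,3R)-2-[4-(benzyloxy)-3-methoxyphenyl]-3-(hydroxymethyl)-7-methoxy-2,3-dihydro-1-benzofuran-5-yl}-3-{[4-(benzyloxy)-3-methoxyphenyl]methyl}-4-(hydroxymethyl)oxolan-3-ol | COc1cc(C[C@@]2(O)CO[C@@H](c3cc(OC)c4c(c3)[C@H](CO)[C@H](c3ccc(OCc5ccccc5)c(OC)c3)O4)[C@H]2CO)ccc1OCc1ccccc1 | intermediate
28 | (3S,4R,5R)-5-[(2R,3R)-2-(4-hydroxy-3-methoxyphenyl)-3-(hydroxymethyl)-7-methoxy-2,3-dihydro-1-benzofuran-5-yl]-3-[(4-hydroxy-3-methoxyphenyl)methyl]-4-(hydroxymethyl)oxolan-3-ol | COc1cc(C[C@@]2(O)CO[C@@H](c3cc(OC)c4c(c3)[C@H](CO)[C@H](c3ccc(O)c(OC)c3)O4)[C@H]2CO)ccc1O | target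

**Step count and risks**

Total step count: 19. Longest linear sequence: 15 steps (1, 3, 4, 5, 6, 8, 9, 10, 11, 12, 13, 16, 17, 18, 19).

Steps most likely to fail:

1. Step 16 (key heteroannulation). The phenoxide may attack the CH2 terminus of the π-allyl intermediate and give the 3-benzylidene isomer. Ligand control at C2 may be incomplete, and the remote oxolane centres cannot correct it. A palladium hydride may also move the exocyclic double bond into the ring and aromatise the furan. Fallback, which sets out from 20 and 21 and comes back at 24, forms the same two bonds in two known operations. Olefination of 21 with triethyl phosphonoacetate and NaH should give ethyl (2E)-3-[4-(benzyloxy)-3-methoxyphenyl]prop-2-enoate F1. Reduction with i-Bu2AlH should give (2E)-3-[4-(benzyloxy)-3-methoxyphenyl]prop-2-en-1-ol F2, and methyl chloroformate with pyridine should give (2E)-3-[4-(benzyloxy)-3-methoxyphenyl]prop-2-en-1-yl methyl carbonate F3. Iridium-catalysed enantioselective allylic etherification of the lithium phenoxide of 20 with F3 ([Ir(cod)Cl]2, chiral phosphoramidite, THF) should form O1–C2 with branched selectivity and give the (R)-allyl aryl ether (3S,4R,5R)-5-(4-{(1R)-1-[4-(benzyloxy)-3-methoxyphenyl]prop-2-en-1-yl}oxy-3-iodo-5-methoxyphenyl)-3-{[4-(benzyloxy)-3-methoxyphenyl]methyl}-4-{[(tert-butyldimethylsilyl)oxy]methyl}oxolan-3-ol F4. An intramolecular Mizoroki–Heck 5-exo cyclisation (Pd(OAc)2, PPh3, Ag2CO3, MeCN, 60 °C) should then form C3a–C3 and, after β-hydride elimination, give 24.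

2. Step 3 (anti-aldol). The ester side chain may chelate magnesium, which would slow turnover or erode the anti and facial selectivity. Fallback, which sets out from 5 and 2 and comes back at 7: the enolate is preformed with Bu2BOTf and i-Pr2NEt as the dibutylboron Z-enolate of 5 F5. It is added at −78 °C to aldehyde 2 precomplexed with Et2AlCl. This is the open-transition-state, Lewis-acid-mediated anti variant of the auxiliary aldol and should give 7 after oxidative work-up; 7 is lactonised to 8 as in step 3.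

3. Step 11 (lactol reduction). The α-hydroxy oxocarbenium ion may undergo a 1,2-shift, the silyl ether may be lost to the Lewis acid, or the benzylic centre may partly ionise. Fallback, which sets out from 16 and comes back at 18, avoids any cation. LiBH4 in THF should reduce the lactone to (2S,3R,4R)-2-{[4-(benzyloxy)-3-methoxyphenyl]methyl}-3-{[(tert-butyldimethylsilyl)oxy]methyl}-4-[3-methoxy-4-(tosyloxy)phenyl]butane-1,2,4-triol F6. Selective sulfonylation of the primary hydroxyl (TsCl, pyridine, 0 °C) should give the 1-O-tosylate of this triol F7. On warming in pyridine F7 should close by 5-exo-tet attack of the benzylic hydroxyl on the primary carbon, with retention at the aryl-bearing carbon, to give 18.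

**Further compounds**

F1 | step 16 | ethyl (2E)-3-[4-(benzyloxy)-3-methoxyphenyl]prop-2-enoate | CCOC(=O)/C=C/c1ccc(OCc2ccccc2)c(OC)c1
F2 | step 16 | (2E)-3-[4-(benzyloxy)-3-methoxyphenyl]prop-2-en-1-ol | OC/C=C/c1ccc(OCc2ccccc2)c(OC)c1
F3 | step 16 | (2E)-3-[4-(benzyloxy)-3-methoxyphenyl]prop-2-en-1-yl methyl carbonate | COC(=O)OC/C=C/c1ccc(OCc2ccccc2)c(OC)c1
F4 | step 16 | (3S,4R,5R)-5-(4-{(1R)-1-[4-(benzyloxy)-3-methoxyphenyl]prop-2-en-1-yl}oxy-3-iodo-5-methoxyphenyl)-3-{[4-(benzyloxy)-3-methoxyphenyl]methyl}-4-{[(tert-butyldimethylsilyl)oxy]methyl}oxolan-3-ol | COc1cc(C[C@@]2(O)CO[C@@H](c3cc(I)c(O[C@H](C=C)c4ccc(OCc5ccccc5)c(OC)c4)c(OC)c3)[C@H]2CO[Si](C)(C)C(C)(C)C)ccc1OCc1ccccc1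
F5 | step 3 | dibutylboron Z-enolate of 5 | CCCCB(CCCC)O/C(=C\CC(=O)OC)N1[C@H](Cc2ccccc2)COC1=O
F6 | step 11 | (2S,3R,4R)-2-{[4-(benzyloxy)-3-methoxyphenyl]methyl}-3-{[(tert-butyldimethylsilyl)oxy]methyl}-4-[3-methoxy-4-(tosyloxy)phenyl]butane-1,2,4-triol | COc1cc(C[C@@](O)(CO)[C@H](CO[Si](C)(C)C(C)(C)C)[C@@H](O)c2ccc(OS(=O)(=O)c3ccc(C)cc3)c(OC)c2)ccc1OCc1ccccc1
F7 | step 11 | 1-O-tosylate of triol F6 | COc1cc(C[C@@](O)(COS(=O)(=O)c2ccc(C)cc2)[C@H](CO[Si](C)(C)C(C)(C)C)[C@@H](O)c2ccc(OS(=O)(=O)c3ccc(C)cc3)c(OC)c2)ccc1OCc1ccccc1
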